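Retrosynthesis: the C11–C20 epoxide oxygen, the C6 chloride (from a C6 alcohol, inversion) and the C8–OH/C17–H pair (from a C8=C17 butenolide) are removed, then the C1–C10 bond is cut.
Enabling feature: quaternary C1 (methyl C15, flanked by oxygenated C2 and C14) is bonded to C10, and the next atom C11 carries the one-carbon branch C20. Ring A (C1, C10–C14) and the ten-membered ring (C1–C10) therefore merge into one 14-membered carbocycle C1–C14 in which a C10=C11 alkene faces the tertiary end of a C1–C2 epoxide.
The macrocycle is cut at C14–C1 (vinyl iodide plus aldehyde), C6–C7 (vinylogous aldol) and C8–C9 (enol triflate plus enal). This gives a geranyl-derived C9–C14 enal, a tetronic-acid-derived butenolide (C7, C8, C17–C19) and a C1–C6 iodo-enal.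
Forward order: C8–C9, C6–C7, macrocyclisation at C14–C1, epoxidation, transannular closure of ring A (the ten-membered ring appears in the same event), then lactone hydroxylation, chloride and acetate installation, C11=C20 epoxidation.
Stereochemistry: C9 and C14 from ligand-controlled Ni/Cr additions; C6/C7 from a BINOL–titanium aldol; C1/C2 from hydroxyl-directed epoxidation; C1 (inversion) and C10 in the cyclisation; C8 and C17 from face-selective epoxidation and enolate protonation; C6 by inversion; C11 by attack anti to the axial C15 methyl.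

Key step: step 17

Remark: locants C1–C20 are briarane locants (C15 methyl on C1, C16 methylidene on C5, C18 methyl on C17, C19 lactone carbonyl, C20 on C11); TBS = tert-butyldimethylsilyl, TES = triethylsilyl; L* = N-[2-(4-isopropyl-4,5-dihydro-1,3-oxazol-2-yl)-6-methylphenyl]methanesulfonamide; for L* and BINOL the antipode that delivers the stated configuration is meant, and the sense of induction has to be confirmed on the real substrates; 1, 7 and 12 are taken as catalogue chemicals.

Step 1
Reactants: 1 geranyl acetate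
Product: 2 (2E)-5-(3,3-dimethyloxiran-2-yl)-3-methylpent-2-en-1-yl acetate (racemic at the oxirane)
Conditions: mCPBA (1.0 equiv), CH2Cl2, 0 °C
Reagents that add atoms: 3-chloroperoxybenzoic acid (mCPBA), O=C(OO)c1cccc(Cl)c1
Why: Prilezhaev epoxidation should pick the electron-rich distal trisubstituted alkene because the other alkene is deactivated by the allylic acetate; the oxirane stereocentre is destroyed in step 2.

Step 2
Reactants: 2 6,7-epoxygeranyl acetate
Product: 3 (2E)-3-methyl-6-oxohex-2-en-1-yl acetate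
Conditions: H5IO6, THF–Et2O, 0 °C
Reagents that add atoms: none
Why: periodic acid hydrolyses the epoxide and cleaves the resulting glycol in one operation (oxidative glycol cleavage), leaving the future C14 aldehyde.

Step 3
Reactants: 3 (2E)-3-methyl-6-oxohex-2-en-1-yl acetate
Product: 5 (2E)-6,6-dimethoxy-3-methylhex-2-en-1-ol, via acetal acetate 4 (not isolated)
Conditions: HC(OMe)3, PPTS (cat.), MeOH, rt; then K2CO3 (0.3 equiv), rt
Reagents that add atoms: trimethyl orthoformate, COC(OC)OC
Why: acid-catalysed acetalisation masks the saturated aldehyde, and base-catalysed methanolysis of the acetate (transesterification) then frees the allylic alcohol in the same pot.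

Step 4
Reactants: 5 (2E)-6,6-dimethoxy-3-methylhex-2-en-1-ol
Product: 6 (2E)-6,6-dimethoxy-3-methylhex-2-enal
Conditions: MnO2, CH2Cl2, rt
Reagents that add atoms: none
Why: MnO2 oxidation is selective for allylic alcohols and should keep the E geometry of the C10=C11 alkene.

Step 5
Reactants: 7 3-methyltetronic acid
Product: 8 4-methyl-5-oxo-2,5-dihydrofuran-3-yl trifluoromethanesulfonate
Conditions: Tf2O, Et3N, CH2Cl2, −78 °C
Reagents that add atoms: trifluoromethanesulfonic anhydride, O=S(=O)(OS(=O)(=O)C(F)(F)F)C(F)(F)F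
Why: O-sulfonylation of the vinylogous acid (enol triflate formation) turns C8 into the electrophilic partner for a Ni/Cr coupling.

Step 6
Reactants: 6 (2E)-6,6-dimethoxy-3-methylhex-2-enal; 8 4-methyl-5-oxo-2,5-dihydrofuran-3-yl trifluoromethanesulfonate
Product: 9 4-[(1S,2E)-1-hydroxy-6,6-dimethoxy-3-methylhex-2-en-1-yl]-3-methylfuran-2(5H)-one
Conditions: CrCl2 (4 equiv), L* (4.4 equiv), Et3N, NiCl2 (cat.), THF, rt
Reagents that add atoms: none
Why: Nozaki–Hiyama–Kishi coupling, in which zerovalent nickel inserts into the enol triflate, the alkenylchromium adds 1,2 to the enal, and the chromium-bound chiral sulfonamide alone chooses the aldehyde face and should set 9S.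

Step 7
Reactants: 9 4-[(1S,2E)-1-hydroxy-6,6-dimethoxy-3-methylhex-2-en-1-yl]-3-methylfuran-2(5H)-one
Product: 10 4-[(1S,2E)-1-(tert-butyldimethylsilyloxy)-6,6-dimethoxy-3-methylhex-2-en-1-yl]-3-methylfuran-2(5H)-one
Conditions: TBSCl, imidazole, DMF, rt
Reagents that add atoms: tert-butyldimethylsilyl chloride, CC(C)(C)[Si](C)(C)Cl
Why: standard silyl ether formation on the secondary allylic alcohol; the TBS group carries O9 through to step 23.

Step 8
Reactants: 10 C9 TBS ether of the butenolide
Product: 11 3-methyl-4-[(1S,2E)-1-(tert-butyldimethylsilyloxy)-6,6-dimethoxy-3-methylhex-2-en-1-yl]-2-(trimethylsilyloxy)furan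
Conditions: TMSOTf, Et3N (2 equiv), CH2Cl2, −20 °C; non-aqueous work-up, used directly
Reagents that add atoms: trimethylsilyl trifluoromethanesulfonate, C[Si](C)(C)OS(=O)(=O)C(F)(F)F
Why: soft enolisation of the butenolide at C7 (silyl triflate/amine) gives the aromatic 2-silyloxyfuran needed for the vinylogous Mukaiyama aldol, and the amine excess should keep the acetal untouched.

Step 9
Reactants: 12 hept-5-yn-1-ol
Product: 14 (5E)-6-iodohept-5-en-1-ol, via alkenylzirconocene 13 (not isolated)
Conditions: Cp2Zr(H)Cl (3 equiv), THF, 50 °C; then I2, 0 °C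
Reagents that add atoms: iodine, II
Why: syn-hydrozirconation of the 2-alkyne with excess Cp2Zr(H)Cl (one equivalent is consumed by the hydroxyl) equilibrates zirconium to the less hindered methyl-bearing carbon, and iodinolysis with retention gives the (E)-2-iodoalkene that becomes C1.

Step 10
Reactants: 14 (5E)-6-iodohept-5-en-1-ol
Product: 15 (5E)-6-iodohept-5-enal
Conditions: DMP, CH2Cl2, rt
Reagents that add atoms: none
Why: Dess–Martin oxidation of the primary alcohol is mild enough for the vinyl iodide.

Step 11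
Reactants: 15 (5E)-6-iodohept-5-enal
Product: 16 (5E)-6-iodo-2-methylidenehept-5-enal
Conditions: 37% aq. CH2O, pyrrolidine (10 mol %), EtCO2H (10 mol %), i-PrOH, 45 °C
Reagents that add atoms: formaldehyde, C=O
Why: amine/acid-catalysed Mannich condensation with formaldehyde followed by elimination (organocatalytic α-methylenation of an aldehyde) installs the C5=C16 methylidene.

Step 12
Reactants: 11 2-(trimethylsilyloxy)furan; 16 (5E)-6-iodo-2-methylidenehept-5-enal
Product: 18 (5R)-5-[(1R,5E)-1-hydroxy-6-iodo-2-methylidenehept-5-en-1-yl]-4-[(1S,2E)-1-(tert-butyldimethylsilyloxy)-3-methyl-6-oxohex-2-en-1-yl]-3-methylfuran-2(5H)-one, via silyl ether acetal 17 (not isolated)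
Conditions: Ti(Oi-Pr)4 (20 mol %), BINOL (20 mol %), Et2O, −20 °C; then 1 M aq. HCl, THF, 0 °C to rt
Reagents that add atoms: water, O
Why: vinylogous Mukaiyama aldol, in which the BINOL–titanium complex chooses the face of the enal (6R) and the open transition state of the γ-attack through C7 gives the threo pair (7R; lactone oxygen and 6-OH on opposite sides in the Fischer projection), while the acidic work-up removes the O6 silyl group and the dimethyl acetal.

Step 13
Reactants: 18 hydroxy aldehyde
Product: 19 (5R)-5-[(1R,5E)-6-iodo-2-methylidene-1-(triethylsilyloxy)hept-5-en-1-yl]-4-[(1S,2E)-1-(tert-butyldimethylsilyloxy)-3-methyl-6-oxohex-2-en-1-yl]-3-methylfuran-2(5H)-one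
Conditions: TESCl, imidazole, DMF, 0 °C
Reagents that add atoms: triethylsilyl chloride, CC[Si](Cl)(CC)CC
Why: silyl ether formation leaves the aldehyde alone, and TES is chosen so that O6 can later be freed beside the two TBS ethers.

Step 14
Reactants: 19 iodo-aldehyde (seco compound)
Product: 20 macrocyclic allylic alcohol (1E,10E; 6R,7R,9S,14S): 14-membered ring C1–C14 with 14-OH, 9-OTBS, 6-OTES, C5=C16 methylidene and the C7–O–C19 butenolide (C8=C17)
Conditions: CrCl2 (8 equiv), L* (9 equiv), Et3N, NiCl2 (0.2 equiv), THF, 2 mM, rt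
Reagents that add atoms: none
Why: intramolecular Nozaki–Hiyama–Kishi reaction at high dilution closes the C14–C1 bond with retention of the E alkene geometry, and the chromium-bound chiral sulfonamide should control the aldehyde face and set 14S.

Step 15
Reactants: 20 macrocyclic allylic alcohol
Product: 21 epoxy alcohol: 20 with a trans-1,2-epoxide (1S,2S) erythro to the 14S hydroxyl
Conditions: VO(acac)2 (cat.), TBHP, CH2Cl2, 0 °C
Reagents that add atoms: tert-butyl hydroperoxide, CC(C)(C)OO
Why: vanadium-catalysed hydroxyl-directed epoxidation touches only the allylic-alcohol alkene C1=C2 and, with A(1,2) strain from C15 fixing the reactive rotamer, should deliver oxygen erythro to O14, which sets C1 and C2.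

Step 16
Reactants: 21 epoxy alcohol
Product: 22 epoxy-butenolide macrocycle with 9- and 14-OTBS and 6-OTES (1R,2S,6R,7R,9S,14S; 10E)
Conditions: TBSOTf, 2,6-lutidine, CH2Cl2, −78 °C
Reagents that add atoms: tert-butyldimethylsilyl trifluoromethanesulfonate, CC(C)(C)[Si](C)(C)OS(=O)(=O)C(F)(F)F
Why: silyl triflate/lutidine silylation handles the hindered epoxy alcohol at low temperature, and a silyl ether at O14 cannot take part in the epoxide opening of step 17.

Step 17
Reactants: 22 epoxy-butenolide macrocycle
Product: 23 bicyclo[8.4.0] core (1S,2S,6R,7R,9S,10S,14S): ring A fused to the ten-membered ring, free 2-OH, C11=C20 and C5=C16 methylidenes, 9- and 14-OTBS, 6-OTES, butenolide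
Conditions: Et2AlCl (2.5 equiv), CH2Cl2, −78 to −30 °C; then sat. aq. NaHCO3
Reagents that add atoms: none
Why: Proposed new method: Et2AlCl binds the epoxide oxygen, the C1–O bond at the tertiary carbon ionises while C10 of the trisubstituted C10=C11 alkene attacks C1 from the side opposite the oxygen, and the C11 cation is quenched by loss of a C20 proton to the aluminium-bound base (ethane leaves, no HCl forms); the closest known chemistry is the Lewis-acid transannular epoxide–alkene cyclisation of macrocyclic terpene epoxides and dialkylaluminium-chloride-promoted ene-type cyclisations. Ring A closes 6-exo-tet with respect to the epoxide and 6-endo-trig with respect to the alkene, and the ten-membered ring is what remains of the macrocycle on the other side of the new C1–C10 bond. C1 is set by inversion at the epoxide carbon fixed in step 15, C10 by a chair transition state in which the E alkene places C9 equatorial and the C2 arm is equatorial too, so that C15 and H10 end up trans-diaxial, and C2 keeps its configuration. The step needs site selectivity for C10=C11 over C5=C16 (attack by C16 would place a cation next to the silyloxy-bearing C6), opening at tertiary C1 and not at C2, and proton loss toward C20 (the methyl protons are the ones within reach of the C2–O–Al base). The O14 silyl ether cannot close an acyloxonium ring onto C1, and in the reactive chair no C14 substituent is antiperiplanar to the breaking C1–O bond, which disfavours a semipinacol shift.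

Step 18
Reactants: 23 bicyclic alcohol
Product: 24 2-O-isobutyrate of 23
Conditions: (i-PrCO)2O, DMAP, Et3N, CH2Cl2, rt
Reagents that add atoms: isobutyric anhydride, CC(C)C(=O)OC(=O)C(C)C
Why: DMAP-catalysed acylation (Steglich-type) of the only free hydroxyl, the neopentylic C2–OH revealed in step 17.

Step 19
Reactants: 24 bicyclic butenolide isobutyrate
Product: 25 8,17-epoxy lactone (8S,17R), oxygen on the lactone face syn to C6
Conditions: TBHP, n-BuLi, THF, −20 to 0 °C
Reagents that add atoms: tert-butyl hydroperoxide, CC(C)(C)OO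
Why: nucleophilic (Weitz–Scheffer) epoxidation, in which tert-butylperoxide adds reversibly to C8 and the enolate closes onto oxygen; closure is expected through the adduct with O8 syn to C6 and C9 anti to it, the arrangement that avoids eclipsing C6 and C9 within the ten-membered ring, and this sets C8.

Step 20
Reactants: 25 8,17-epoxy lactone
Product: 26 8-hydroxy lactone (8-OH syn to C6, 17R with C18 syn to 8-OH), 6-OTES, 9- and 14-OTBS, 2-O-isobutyrate
Conditions: SmI2 (2.5 equiv), MeOH, THF, −78 °C
Reagents that add atoms: none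
Why: SmI2 reduction of the α,β-epoxy lactone cleaves the C17–O bond next to the carbonyl, and the samarium enolate should be protonated by methanol anti to the bulky C8–O–Sm group, giving 17R, which is also the more stable epimer (C18 anti to C9).

Step 21
Reactants: 26 8-hydroxy lactone TES ether
Product: 27 6,8-diol (6R), 9- and 14-OTBS, 2-O-isobutyrate
Conditions: PPTS, MeOH–CH2Cl2, 0 °C
Reagents that add atoms: none
Why: acid-catalysed methanolysis (selective desilylation) removes the secondary TES ether much faster than the two hindered secondary TBS ethers.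

Step 22
Reactants: 27 6,8-diol
Product: 28 (6S)-6-chloride, 8-OH free, 9- and 14-OTBS, 2-O-isobutyrate
Conditions: PPh3, hexachloroacetone, CH2Cl2, −20 °C
Reagents that add atoms: hexachloroacetone, ClC(Cl)(Cl)C(=O)C(Cl)(Cl)Cl
Why: Appel-type chlorination, in which chloride displaces the allylic alkoxyphosphonium group by direct SN2 attack with inversion (6R alcohol to 6S chloride) and little allylic transposition at low temperature, while the tertiary 8-OH does not react.

Step 23
Reactants: 28 6-chloride bis-TBS ether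
Product: 29 9,14-diol (1R,2S,6S,7R,8R,9S,10S,14S,17R)
Conditions: HF·pyridine, pyridine, THF, 0 °C to rt
Reagents that add atoms: none
Why: fluoride-mediated desilylation under buffered acidic conditions should free O9 and O14 without touching the esters, the lactone or the allylic chloride.

Step 24
Reactants: 29 9,14-diol
Product: 30 9,14-diacetate (the 11,20-deoxy target, C11=C20 methylidene)
Conditions: Ac2O, DMAP, Et3N, CH2Cl2, 0 °C to rt
Reagents that add atoms: acetic anhydride, CC(=O)OC(C)=O
Why: DMAP-catalysed acetylation of the two secondary alcohols; the tertiary C8–OH is too hindered to react under these conditions.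

Step 25
Reactants: 30 9,14-diacetate
Product: 31 CNP0284862.1 (1R,2S,6S,7R,8R,9S,10S,11R,14S,17R)
Conditions: dimethyldioxirane, acetone, −20 °C
Reagents that add atoms: dimethyldioxirane, CC1(C)OO1
Why: electrophilic epoxidation under neutral conditions should pick C11=C20 because C5=C16 is deactivated by the allylic chlorine, and oxygen should enter anti to the axial C15 methyl (1,3-diaxial shielding of the other face), setting 11R.

Compound list
1 | geranyl acetate, (2E)-3,7-dimethylocta-2,6-dien-1-yl acetate | CC(C)=CCC/C(C)=C/COC(C)=O | starting material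
2 | (2E)-5-(3,3-dimethyloxiran-2-yl)-3-methylpent-2-en-1-yl acetate (racemic oxirane) | CC(=O)OC/C=C(\C)CCC1OC1(C)C | intermediate
3 | (2E)-3-methyl-6-oxohex-2-en-1-yl acetate | CC(=O)OC/C=C(\C)CCC=O | intermediate
4 | (2E)-6,6-dimethoxy-3-methylhex-2-en-1-yl acetate | CC(=O)OC/C=C(\C)CCC(OC)OC | intermediate
5 | (2E)-6,6-dimethoxy-3-methylhex-2-en-1-ol | OC/C=C(\C)CCC(OC)OC | intermediate
6 | (2E)-6,6-dimethoxy-3-methylhex-2-enal | O=C/C=C(\C)CCC(OC)OC | intermediate
7 | 3-methyltetronic acid, 4-hydroxy-3-methylfuran-2(5H)-one | CC1=C(O)COC1=O | starting material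
8 | 4-methyl-5-oxo-2,5-dihydrofuran-3-yl trifluoromethanesulfonate | CC1=C(OS(=O)(=O)C(F)(F)F)COC1=O | intermediate
9 | 4-[(1S,2E)-1-hydroxy-6,6-dimethoxy-3-methylhex-2-en-1-yl]-3-methylfuran-2(5H)-one | COC(OC)CC/C(C)=C/[C@H](O)C1=C(C)C(=O)OC1 | intermediate
10 | 4-[(1S,2E)-1-(tert-butyldimethylsilyloxy)-6,6-dimethoxy-3-methylhex-2-en-1-yl]-3-methylfuran-2(5H)-one | COC(OC)CC/C(C)=C/[C@H](O[Si](C)(C)C(C)(C)C)C1=C(C)C(=O)OC1 | intermediate
11 | 3-methyl-4-[(1S,2E)-1-(tert-butyldimethylsilyloxy)-6,6-dimethoxy-3-methylhex-2-en-1-yl]-2-(trimethylsilyloxy)furan | COC(OC)CC/C(C)=C/[C@H](O[Si](C)(C)C(C)(C)C)c1coc(O[Si](C)(C)C)c1C | intermediate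
12 | hept-5-yn-1-ol | CC#CCCCCO | starting material
13 | alkenylzirconocene: (2E)-hept-2-en-2-yl zirconocene chloride carrying a zirconocene chloride alkoxide at C7 | C/C(=C\CCCCO[Zr](Cl)(C1C=CC=C1)C1C=CC=C1)[Zr](Cl)(C1C=CC=C1)C1C=CC=C1 | intermediate
14 | (5E)-6-iodohept-5-en-1-ol | C/C(I)=C\CCCCO | intermediate
15 | (5E)-6-iodohept-5-enal | C/C(I)=C\CCCC=O | intermediate
16 | (5E)-6-iodo-2-methylidenehept-5-enal | C/C(I)=C\CCC(=C)C=O | intermediate
17 | (5R)-5-[(1R,5E)-6-iodo-2-methylidene-1-(trimethylsilyloxy)hept-5-en-1-yl]-4-[(1S,2E)-1-(tert-butyldimethylsilyloxy)-6,6-dimethoxy-3-methylhex-2-en-1-yl]-3-methylfuran-2(5H)-one | C/C(I)=C\CCC(=C)[C@@H](O[Si](C)(C)C)[C@@H]1OC(=O)C(C)=C1[C@@H](O[Si](C)(C)C(C)(C)C)/C=C(\C)CCC(OC)OC | intermediate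
18 | (5R)-5-[(1R,5E)-1-hydroxy-6-iodo-2-methylidenehept-5-en-1-yl]-4-[(1S,2E)-1-(tert-butyldimethylsilyloxy)-3-methyl-6-oxohex-2-en-1-yl]-3-methylfuran-2(5H)-one | C/C(I)=C\CCC(=C)[C@@H](O)[C@@H]1OC(=O)C(C)=C1[C@@H](O[Si](C)(C)C(C)(C)C)/C=C(\C)CCC=O | intermediate
19 | (5R)-5-[(1R,5E)-6-iodo-2-methylidene-1-(triethylsilyloxy)hept-5-en-1-yl]-4-[(1S,2E)-1-(tert-butyldimethylsilyloxy)-3-methyl-6-oxohex-2-en-1-yl]-3-methylfuran-2(5H)-one | C/C(I)=C\CCC(=C)[C@@H](O[Si](CC)(CC)CC)[C@@H]1OC(=O)C(C)=C1[C@@H](O[Si](C)(C)C(C)(C)C)/C=C(\C)CCC=O | intermediate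
20 | macrocyclic allylic alcohol: 14-membered ring C1–C14, (1E)-C1=C2 with C15 on C1, (10E)-C10=C11 with C20 on C11, C5=C16 methylidene, butenolide C7–O–C19(=O)–C17(C18)=C8, (6R)-OTES, (7R), (9S)-OTBS, (14S)-OH | C=C1CC/C=C(C)/[C@@H](O)CC/C(C)=C/[C@H](O[Si](C)(C)C(C)(C)C)C2=C(C)C(=O)O[C@H]2[C@@H]1O[Si](CC)(CC)CC | intermediate
21 | epoxy alcohol: 20 with the trans-(1S,2S)-1,2-epoxide erythro to the (14S)-hydroxyl | C=C1CC[C@@H]3O[C@@]3(C)[C@@H](O)CC/C(C)=C/[C@H](O[Si](C)(C)C(C)(C)C)C2=C(C)C(=O)O[C@H]2[C@@H]1O[Si](CC)(CC)CC | intermediate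
22 | key precursor: 14-O-TBS ether of 21 (1R,2S,6R,7R,9S,14S; 10E), 9-OTBS, 6-OTES, butenolide | C=C1CC[C@@H]3O[C@@]3(C)[C@@H](O[Si](C)(C)C(C)(C)C)CC/C(C)=C/[C@H](O[Si](C)(C)C(C)(C)C)C2=C(C)C(=O)O[C@H]2[C@@H]1O[Si](CC)(CC)CC | intermediate
23 | bicyclo[8.4.0] core (1S,2S,6R,7R,9S,10S,14S): ring A (C1, C10–C14) fused to the ten-membered ring (C1–C10), 2-OH, C11=C20 and C5=C16 methylidenes, 9- and 14-OTBS, 6-OTES, butenolide | C=C1CC[C@H](O)[C@@]2(C)[C@@H](O[Si](C)(C)C(C)(C)C)CCC(=C)[C@@H]2[C@H](O[Si](C)(C)C(C)(C)C)C2=C(C)C(=O)O[C@H]2[C@@H]1O[Si](CC)(CC)CC | intermediate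
24 | 2-O-isobutyrate of 23 | C=C1CC[C@H](OC(=O)C(C)C)[C@@]2(C)[C@@H](O[Si](C)(C)C(C)(C)C)CCC(=C)[C@@H]2[C@H](O[Si](C)(C)C(C)(C)C)C2=C(C)C(=O)O[C@H]2[C@@H]1O[Si](CC)(CC)CC | intermediate
25 | (8S,17R)-8,17-epoxide of 24, epoxide oxygen syn to C6 on the lactone | C=C1CC[C@H](OC(=O)C(C)C)[C@@]2(C)[C@@H](O[Si](C)(C)C(C)(C)C)CCC(=C)[C@@H]2[C@H](O[Si](C)(C)C(C)(C)C)[C@]2(O3)[C@]3(C)C(=O)O[C@H]2[C@@H]1O[Si](CC)(CC)CC | intermediate
26 | 8-hydroxy-17-H lactone (8-OH syn to C6, 17R), 6-OTES, 9- and 14-OTBS, 2-O-isobutyrate | C=C1CC[C@H](OC(=O)C(C)C)[C@@]2(C)[C@@H](O[Si](C)(C)C(C)(C)C)CCC(=C)[C@@H]2[C@H](O[Si](C)(C)C(C)(C)C)[C@]2(O)[C@@H](C)C(=O)O[C@H]2[C@@H]1O[Si](CC)(CC)CC | intermediate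
27 | (6R)-6,8-diol, 9- and 14-OTBS, 2-O-isobutyrate | C=C1CC[C@H](OC(=O)C(C)C)[C@@]2(C)[C@@H](O[Si](C)(C)C(C)(C)C)CCC(=C)[C@@H]2[C@H](O[Si](C)(C)C(C)(C)C)[C@]2(O)[C@@H](C)C(=O)O[C@H]2[C@@H]1O | intermediate
28 | (6S)-6-chloride, 8-OH, 9- and 14-OTBS, 2-O-isobutyrate | C=C1CC[C@H](OC(=O)C(C)C)[C@@]2(C)[C@@H](O[Si](C)(C)C(C)(C)C)CCC(=C)[C@@H]2[C@H](O[Si](C)(C)C(C)(C)C)[C@]2(O)[C@@H](C)C(=O)O[C@H]2[C@H]1Cl | intermediate
29 | 9,14-diol of the 6-chloride (1R,2S,6S,7R,8R,9S,10S,14S,17R) | C=C1CC[C@H](OC(=O)C(C)C)[C@@]2(C)[C@@H](O)CCC(=C)[C@@H]2[C@H](O)[C@]2(O)[C@@H](C)C(=O)O[C@H]2[C@H]1Cl | intermediate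
30 | 9,14-diacetate with C11=C20 methylidene (11,20-deoxy target) | C=C1CC[C@H](OC(=O)C(C)C)[C@@]2(C)[C@@H](OC(C)=O)CCC(=C)[C@@H]2[C@H](OC(C)=O)[C@]2(O)[C@@H](C)C(=O)O[C@H]2[C@H]1Cl | intermediate
31 | CNP0284862.1 (1R,2S,6S,7R,8R,9S,10S,11R,14S,17R) | C=C1CC[C@H](OC(=O)C(C)C)[C@@]2(C)[C@@H](OC(C)=O)CC[C@]3(CO3)[C@@H]2[C@H](OC(C)=O)[C@]2(O)[C@@H](C)C(=O)O[C@H]2[C@H]1Cl | target

Total step count: 25.
Longest linear sequence: 21 steps from geranyl acetate 1 (steps 1–4, 6–8, 12–25).

Steps most likely to fail

1. Step 17 (proposed new method). What may go wrong: proton loss from C12 or C10 in place of C20, attack of C16 on C1, a 1,2-shift from C14 to C1, or closure through the alternative chair. Fallback: the fallback sets out from 22 and opens the epoxide homolytically. Cp2TiCl (trivalent titanium, made from Cp2TiCl2 and Mn dust in THF at rt) gives the tertiary C1 radical, which adds 6-endo to C10. The C11 radical is trapped by a second Cp2TiCl, and β-hydride elimination toward the methyl group gives the C11=C20 methylidene. Aqueous work-up returns to the route at 23. Titanocene-mediated radical epoxide–alkene cyclisation, transannular cases included, is known chemistry, and its termination is biased toward exocyclic alkenes. No new isolated compound arises (F0).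

2. Step 19. What may go wrong: peroxide addition on the lactone face anti to C6, which would give the C8 epimer, or base-induced epimerisation at C7. Fallback: the fallback sets out from 24 and delivers O8 from O6 through a tether. Acid-catalysed methanolysis of the TES ether (PPTS, MeOH) gives the C6 alcohol F1. Benzaldehyde with catalytic KOt-Bu (THF, 0 °C) forms the hemiacetal alkoxide, which adds in conjugate fashion to C8 of the butenolide. The six-membered tether can only reach the face syn to C6, and the enolate is protonated under equilibrating conditions, giving the benzylidene acetal F2. Aqueous acetic acid (40 °C) cleaves the acetal, and the route is rejoined at 27, steps 19 to 21 being bypassed.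

3. Step 14. What may go wrong: oligomerisation at the concentration needed for a ligand-bound chromium reagent, or weak ligand control of the aldehyde face in the macrocyclic transition state, which would give a C14 epimer mixture. Fallback: the fallback sets out from 20 obtained as the C14 epimer mixture (closure without L*, CrCl2/NiCl2 in DMSO at high dilution). Dess–Martin oxidation gives the macrocyclic enone F3. Corey–Bakshi–Shibata reduction ((R)-2-methyl-CBS-oxazaborolidine, catecholborane, toluene, −78 °C) then returns 20 with the 14S configuration under reagent control.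

Further compounds
F0 | step 17 | none | none
F1 | step 19 | C6 alcohol of the bicyclic butenolide (6-OH, 9- and 14-OTBS, 2-O-isobutyrate) | C=C1CC[C@H](OC(=O)C(C)C)[C@@]2(C)[C@@H](O[Si](C)(C)C(C)(C)C)CCC(=C)[C@@H]2[C@H](O[Si](C)(C)C(C)(C)C)C2=C(C)C(=O)O[C@H]2[C@@H]1O
F2 | step 19 | 6,8-O-benzylidene acetal of the 8-hydroxy-17-H lactone (phenyl equatorial, 17R) | C=C1CC[C@H](OC(=O)C(C)C)[C@@]2(C)[C@@H](O[Si](C)(C)C(C)(C)C)CCC(=C)[C@@H]2[C@H](O[Si](C)(C)C(C)(C)C)[C@]2(O3)[C@@H](C)C(=O)O[C@H]2[C@@H]1O[C@H]3c1ccccc1
F3 | step 14 | macrocyclic C14 enone (14-oxo analogue of 20) | C=C1CC/C=C(C)/C(=O)CC/C(C)=C/[C@H](O[Si](C)(C)C(C)(C)C)C2=C(C)C(=O)O[C@H]2[C@@H]1O[Si](CC)(CC)CC
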